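**Remark:** atom labels C1 to O25 count the atoms of the target SMILES from left to right; enone ketal 1 is taken as a catalogue compound.

## Analysis of the target

The target is a C20 lactone on a bicyclo[4.3.1]decane: ring A (six-membered: C17, C19, C20, C22, C23, C24) and ring B (seven-membered: C13 to C17, C19, C20) share C17–C19–C20, and a δ-lactone (ring C: C8, C9, O10, C11, C13, C14) is fused to ring B across C13–C14. There are five stereocentres, (13R,14S,17S,20R,24S). The bridgeheads are C17 (quaternary, methyl C18) and C20 (tertiary carbinol, O21). O25 on C24 is cis to the C17 methyl group and anti to the C13–C16 bridge, so it is axial on ring A. H13 and H14 are trans, so the ring B/C fusion is trans. Ring C carries the exocyclic C7=C8 alkene with C6 cis to C14, extended by the E alkene C5=C6 to the tertiary carbinol C2; this dienyl carbinol ionises easily in acid. C13–H is alpha to the lactone carbonyl and beta to O21, so strong base is equally unwelcome. The hard points are three: the two bridgeheads must be set relative to each other; the axial C24 hydroxyl should not be available by hydride reduction of a C24 ketone, since hydride should enter anti to the C13–C16 bridge; and C8 must be attached to C14 on a defined face of a hindered bridged enoate with control of the alkene geometry. The strategy rests on one feature: on ring B, C8 (on C14) is 1,3 and cis to O21 (on C20). An ester on O21 can therefore deliver C8 to C14, and its carbonyl C9 then directs the C7=C8 olefination to the isomer that has the target geometry once C9 is reduced.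

## Retrosynthetic reasoning

**28 to 27 to 26.** The two silyl ethers come off last, so the C2 carbinol and O25 stay masked. In 27 the lactone bond O10–C11 is cut to hydroxy acid 26. Only the primary allylic C9 hydroxyl can form a six-membered ring with C11 (O21 is tertiary and would give a four-membered ring), so the forward lactonisation has no competitor.

**26 to 25 to 24.** The C9 hydroxyl and the free O21 hydroxyl of 26 are read as the two ends of an ester. Raising C9 to the carbonyl level and joining it to O21 gives the tethered lactone 24. This turns the 1,3-cis relation of C8 and O21 into a ring. The forward steps must free the C11 acid from its methyl ester without opening the lactone (acid 25), then reduce C9 without touching the carboxylate.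

**24 to 17 + 22 (key disconnection).** In 24 the bonds C7=C8 and C8–C14 are cut together. C8 is the only side-chain carbon bonded to the core, so this cut separates two fragments of similar size. It leaves C8 as a phosphonate-stabilised carbanion on the O21 ester of 17 and C7 as the aldehyde carbon of 22. The forward reaction must add C8 to C14 on the O21 face, protonate C13 so that C11 is trans to C8, and olefinate 22 with the E geometry.

**22 to 18.** The enal is traced through allylic alcohol 21, diol 20 and alkynediol 19 to alkynol 18. The C6–C7 bond is cut next to the alkyne, where an acetylide and a one-carbon electrophile join reliably and the E alkene then follows from a trans-selective reduction.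

**17 to 15 + 16.** The O21–C9 ester bond is cut to alcohol 15 and acid 16.

**15 to 12 to 11.** The C13=C14 alkene is taken out (12), then the C13–C20 bond is cut to keto enoate 11. The cut is made here, not at C16–C17, because closing this bond makes the second bridgehead. The chain on C17 can reach the C20 carbonyl only on its own face, so C20 is set from C17 with no reagent control. The forward step must generate the C13 enolate in the presence of an enolisable ketone, which a conjugate hydride addition to the enoate achieves. The alkene is then restored towards C14, the only side that has hydrogen.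

**11 to 9 + 10, and 9 to 6 + 7.** The C13=C14 bond of 11 is a cross-metathesis of 9 with acrylate 10. The C16–C17 bond of 9 is cut to enone 6 and Grignard reagent 7. The conjugate addition enters anti to the C24 silyloxy group, so C24 controls the quaternary C17 and puts O25 cis to the methyl group. This is why C24 is set first and never passes through a ketone on the bicycle.

**6 to 1.** The enone comes from iodide 4 by methylation and ketal hydrolysis, and 4 from enone ketal 1 by α-iodination (2), enantioselective carbonyl reduction (3) and silylation. The one reagent-controlled stereocentre of the route, C24, is made here.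

## Alternatives that were turned down

**Alternative 1:** Both carbocycles from one cycloaddition. C19–C20 and C22–C23 are cut, which opens rings A and B to a precursor in which a 2-silyloxydiene (C19=C17–C24(OSi)=C23) is tied through C16–C15–C14 to a 2-alkoxy enone (C22=C20(OR)–C13=O). Forward, Lewis-acid chelation of the enone and a type 2 intramolecular Diels–Alder reaction would give bicyclic ketone A1, with the bridgehead C17=C24 bond as a silyl enol ether and O21 already on C20.
- For: no other plan reaches the bicyclo[4.3.1]decane in so few operations, and the tether fixes the regiochemistry. On step economy for the skeleton it is clearly stronger than the nine steps used here to reach 17.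
- Against: C20 is the only stereocentre formed and nothing in the substrate biases it, so the absolute configuration would depend on an enantioselective version of a chelated type 2 cyclisation. C17 would then be methylated through a bridgehead enolate, and the C24 ketone reduced from the face covered by the C13–C16 bridge. The C13 ketone would still have to become the ester-bearing alkene.
- Comparison: after all this the synthesis would stand where 15 stands, with C13, C14 and the diene untouched. The chosen plan spends more steps on the skeleton but derives C17 and C20 from one carbinol, and puts its key step on the problem that A1 leaves open.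

**Alternative 2:** Ring B by (4+3) annulation. C13–C14 and C17–C19 are cut. A rhodium-bound vinylcarbene (carbene carbon C13 with the C11 ester, vinyl unit C20(OSi)=C19) would cyclopropanate the C14=C15 bond of a diene, and the cis-divinylcyclopropane would undergo Cope rearrangement to cycloheptadiene A2.
- For: a chiral dirhodium tetracarboxylate catalyst (Rh2L4) can set the absolute configuration. C14 and C17 are formed together through the boat transition state, and C14 already carries C8–C9 as an acetate arm. In catalytic asymmetric induction and convergence it is stronger than the present route.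
- Against: the rearrangement must form C17–C19 at a fully substituted diene terminus. Ring A is missing: C22 and C23 must be inserted between C20 and C24, with the tertiary carbinol and the C24 carbinol each made under separate control. The C15=C16 alkene must be saturated and C13 brought into the trans relation. The C7=C8 alkene would come from an aldol condensation at C8, where nothing enforces the E geometry.
- Comparison: the chosen strategy gives up the asymmetric key step. In return C14 is set by a tether after the bicycle is complete, and the phosphonate that forms C8–C14 also delivers the alkene as one isomer.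

**Alternative 3:** Ring expansion of a norbornane. C15–C16 is cut and a non-target C13–C24 bond is re-formed. This leads back to a 1-hydroxynorbornane with a methylene group at the future C17 and a vinyl group (C14=C15) on the one-carbon bridge that becomes C13. Forward, its potassium alkoxide would undergo anionic oxy-Cope rearrangement through C16=C17–C24(O)–C13–C14=C15, and the bridgehead enolate would be methylated at C17 to give A3.
- For: A3 is nearly the Michael acceptor of the present route (C13=C14 enoate, O21 on C20, C17 methyl), and it is reached without the reductive aldol and dehydrogenation detour. The rearrangement is driven by strain release. On directness to the enoate it is stronger.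
- Against: the substrate is a densely substituted norbornane (two oxygenated bridgeheads, a quaternary bridge carbon with defined vinyl orientation), and its enantioselective preparation would be long. The C24 ketone of A3 needs the same contra-steric reduction as in alternative 1. Its tert-butyl ester needs acid for removal, which the dienyl carbinol does not tolerate.
- Comparison: A3, like A1, ends before C13, C14 and the side chain. The chosen plan is a more conventional way to the same kind of enoate, with C24 set first, joined to a key step for the part A3 leaves open.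

Key step: step 14

## Route

**Step 1**
Reactants: 1 1,4-dioxaspiro[4.5]dec-6-en-8-one
Product: 2 7-iodo-1,4-dioxaspiro[4.5]dec-6-en-8-one
Conditions: I2, pyridine, CH2Cl2, 0 °C to rt
Reagents that add atoms: iodine, II
Why: α-Iodination of an enone by pyridine-mediated addition–elimination (Johnson iodination); the ketal survives the basic medium and the iodide marks C17 for the methyl group.

**Step 2**
Reactants: 2 7-iodo-1,4-dioxaspiro[4.5]dec-6-en-8-one
Product: 3 (8S)-7-iodo-1,4-dioxaspiro[4.5]dec-6-en-8-ol
Conditions: (R)-Me-CBS oxazaborolidine [(R)-1-methyl-3,3-diphenyltetrahydro-1H,3H-pyrrolo[1,2-c][1,3,2]oxazaborole] (20 mol%), BH3·SMe2, THF, −20 °C; MeOH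
Reagents that add atoms: none
Why: Corey–Bakshi–Shibata reduction; the iodovinyl carbon acts as the large group, so the (R)-catalyst should give the (S)-carbinol (the sense in which it gives (S)-1-phenylethanol), which becomes C24.

**Step 3**
Reactants: 3 (8S)-7-iodo-1,4-dioxaspiro[4.5]dec-6-en-8-ol
Product: 4 tert-butyl{[(8S)-7-iodo-1,4-dioxaspiro[4.5]dec-6-en-8-yl]oxy}dimethylsilane
Conditions: TBSCl, imidazole, DMF, rt
Reagents that add atoms: tert-butyldimethylsilyl chloride, CC(C)(C)[Si](C)(C)Cl
Why: Standard silylation of a secondary allylic alcohol; this ether is carried to the last step.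

**Step 4**
Reactants: 4 tert-butyl{[(8S)-7-iodo-1,4-dioxaspiro[4.5]dec-6-en-8-yl]oxy}dimethylsilane
Product: 6 (4S)-4-(tert-butyldimethylsilyloxy)-3-methylcyclohex-2-en-1-one, via methyl ketal 5 (not isolated)
Conditions: MeZnCl, Pd(PPh3)4 (5 mol%), THF, 50 °C; then 1 M aq. HCl, THF, 0 °C to rt
Reagents that add atoms: methylzinc chloride, C[Zn]Cl; water, O
Why: Negishi coupling of the vinyl iodide installs C18 without moving the alkene; dilute acid then hydrolyses the allylic ketal to the conjugated enone while the secondary TBS ether should survive.

**Step 5**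
Reactants: 6 (4S)-4-(tert-butyldimethylsilyloxy)-3-methylcyclohex-2-en-1-one; 7 but-3-en-1-ylmagnesium bromide
Product: 9 (3S,4S)-3-(but-3-en-1-yl)-4-(tert-butyldimethylsilyloxy)-3-methylcyclohexan-1-one, via silyl enol ether 8 (not isolated)
Conditions: CuBr·SMe2 (20 mol%), Me3SiCl, THF, −78 to −40 °C; then 1 M aq. HCl, 0 °C
Reagents that add atoms: none
Why: Copper-catalysed, Me3SiCl-accelerated conjugate addition of a Grignard reagent to a β,β-disubstituted enone. The nucleophile should enter anti to the pseudoaxial C24 silyloxy group, so C16 ends trans to O25 and the methyl group cis to it; this sets the quaternary C17 (S).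

**Step 6**
Reactants: 9 (3S,4S)-3-(but-3-en-1-yl)-4-(tert-butyldimethylsilyloxy)-3-methylcyclohexan-1-one; 10 methyl acrylate
Product: 11 methyl (2E)-5-[(1S,2S)-2-(tert-butyldimethylsilyloxy)-1-methyl-5-oxocyclohexyl]pent-2-enoate
Conditions: RuCl2(H2IMes)(=CH-C6H4-2-O-i-Pr) (second-generation Hoveyda–Grubbs catalyst, 3 mol%), CH2Cl2, 40 °C
Reagents that add atoms: none
Why: Olefin cross-metathesis of a terminal alkene with an acrylate, E-selective; ketone and silyl ether are inert.

**Step 7**
Reactants: 11 methyl (2E)-5-[(1S,2S)-2-(tert-butyldimethylsilyloxy)-1-methyl-5-oxocyclohexyl]pent-2-enoate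
Product: 12 methyl (1R,6S,7S)-7-(tert-butyldimethylsilyloxy)-1-hydroxy-6-methylbicyclo[4.3.1]decane-2-carboxylate (either C2 epimer)
Conditions: [(Ph3P)CuH]6 (Stryker's reagent, 0.4 equiv), toluene, −40 °C to rt; aq. NH4Cl
Reagents that add atoms: none
Why: Conjugate hydride addition to the enoate gives the C13 copper enolate, which adds to the C20 ketone (reductive aldol cyclisation; the reagent does not reduce the ketone). The chain reaches C20 only on its own face, in the chair with the chain axial, so C13–C20 forms cis to C16 and O21 ends cis to the methyl group: C20 (R) is set by the ring closure. The C13 configuration does not matter.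

**Step 8**
Reactants: 12 methyl (1R,6S,7S)-7-(tert-butyldimethylsilyloxy)-1-hydroxy-6-methylbicyclo[4.3.1]decane-2-carboxylate
Product: 15 methyl (1R,6S,7S)-7-(tert-butyldimethylsilyloxy)-1-hydroxy-6-methylbicyclo[4.3.1]dec-2-ene-2-carboxylate, via selenide 13 (not isolated), via selenoxide 14 (not isolated)
Conditions: LiN(i-Pr)2 (2.4 equiv), THF, −78 to −40 °C; PhSeBr, −78 °C; then AcOH, 30% H2O2, 0 °C to rt
Reagents that add atoms: none
Why: α-Selenenylation of the alkoxide/ester-enolate dianion followed by selenoxide syn-elimination. C20 has no hydrogen, so elimination can only run towards C14 and gives the ring B enoate.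

**Step 9**
Reactants: 15 methyl (1R,6S,7S)-7-(tert-butyldimethylsilyloxy)-1-hydroxy-6-methylbicyclo[4.3.1]dec-2-ene-2-carboxylate; 16 (diethoxyphosphoryl)acetic acid
Product: 17 methyl (1R,6S,7S)-7-(tert-butyldimethylsilyloxy)-1-{[(diethoxyphosphoryl)acetyl]oxy}-6-methylbicyclo[4.3.1]dec-2-ene-2-carboxylate
Conditions: DCC, 4-dimethylaminopyridine (DMAP, 20 mol%), CH2Cl2, 0 to 40 °C
Reagents that add atoms: none
Why: Steglich-type esterification; the activated phosphonoacetic acid can collapse to a phosphonoketene, which acylates tertiary alcohols. The bridgehead-bound hydroxyl is tied back and cannot ionise.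

**Step 10**
Reactants: 18 2-methylbut-3-yn-2-ol
Product: 19 4-methylpent-2-yne-1,4-diol
Conditions: n-BuLi (2.1 equiv), THF, −78 to 0 °C; (CH2O)n, 0 °C to rt; aq. NH4Cl
Reagents that add atoms: formaldehyde (as paraformaldehyde), C=O
Why: Double deprotonation (alkoxide and acetylide) and C-hydroxymethylation of the acetylide.

**Step 11**
Reactants: 19 4-methylpent-2-yne-1,4-diol
Product: 20 (2E)-4-methylpent-2-ene-1,4-diol
Conditions: LiAlH4, THF, reflux; aqueous work-up
Reagents that add atoms: none
Why: Alkoxide-directed trans-hydroalumination of a propargylic alcohol; protonolysis gives the E alkene. With both oxygens as alkoxides no allene can form by loss of oxygen.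

**Step 12**
Reactants: 20 (2E)-4-methylpent-2-ene-1,4-diol
Product: 21 (2E)-4-hydroxy-4-methylpent-2-enal
Conditions: MnO2, CH2Cl2, rt
Reagents that add atoms: none
Why: MnO2 oxidises only the primary allylic alcohol; the tertiary one cannot be oxidised.

**Step 13**
Reactants: 21 (2E)-4-hydroxy-4-methylpent-2-enal
Product: 22 (2E)-4-methyl-4-(triethylsilyloxy)pent-2-enal
Conditions: Et3SiOTf, 2,6-lutidine, CH2Cl2, −78 °C
Reagents that add atoms: triethylsilyl trifluoromethanesulfonate, CC[Si](CC)(CC)OS(=O)(=O)C(F)(F)F
Why: Silyl triflate with a hindered base silylates the tertiary alcohol; the enal has no enolisable position and is untouched.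

**Step 14**
Reactants: 17 methyl (1R,6S,7S)-7-(tert-butyldimethylsilyloxy)-1-{[(diethoxyphosphoryl)acetyl]oxy}-6-methylbicyclo[4.3.1]dec-2-ene-2-carboxylate; 22 (2E)-4-methyl-4-(triethylsilyloxy)pent-2-enal
Product: 24 tethered (E)-alkylidene δ-lactone methyl ester (13R,14S,17S,20R,24S) with the O21–C9(=O)–C8(=C7) bridge from C20 to C14, via phosphono lactone 23 (not isolated)
Conditions: LiCl (4 equiv), DBU (1.5 equiv), MeCN, 0 °C to rt until 17 is consumed; then 22 (1.3 equiv), rt
Reagents that add atoms: none
Why: LiCl and DBU generate the lithium-chelated phosphonoacetate carbanion at C8, which adds to C14 of the C13=C14 enoate; the C13 ester enolate is protonated, the more acidic C8–H of α-phosphono lactone 23 is removed, and this anion olefinates 22 (the closest known reaction type is the telescoped intramolecular Michael addition/Horner–Wadsworth–Emmons olefination of hydroxyl-tethered phosphonoacetates). The temporary δ-lactone O21–C9–C8–C14–C13–C20 closes 6-endo-trig, which needs the ring B conformer with O21 gauche to C14 about C20–C13. C14 (S) is fixed by the tether, because C8 can arrive only on the ring B face that carries O21. C13 (R) should come from kinetic protonation of the exocyclic ester enolate on the open lactone face (syn to C8–H and O21), which leaves C11 trans to C8. Olefination of the α-substituted phosphonate should give the E alkylidene lactone (C6 anti to the C9 carbonyl, cis to C14), as is usual for α-phosphono lactones with conjugated aldehydes. The Michael addition must be complete before 22 is added, otherwise 17 is olefinated directly; 22 has no α- or γ-hydrogen and tolerates the base. Expulsion of the O21 carboxylate from the C13 enolate would give a bridgehead C13=C20 alkene, which is strained but not forbidden in a bicyclo[4.3.1]decane, so the weak base with its ammonium proton source, which never lets the enolate accumulate, is part of the design. 1,2-Attack of the carbanion on the C11 ester should revert, because the stabilised carbanion leaves more easily than methoxide.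

**Step 15**
Reactants: 24 tethered (E)-alkylidene δ-lactone methyl ester
Product: 25 tethered (E)-alkylidene δ-lactone C11 carboxylic acid
Conditions: Me3SnOH (8 equiv), ClCH2CH2Cl, 80 °C; cold dilute aq. HCl wash
Reagents that add atoms: trimethyltin hydroxide, C[Sn](C)(C)O
Why: Me3SnOH cleaves methyl esters under nearly neutral conditions. The lactone is a conjugated ester of a tertiary alcohol and should react more slowly, and no free C13 enolate is formed.

**Step 16**
Reactants: 25 tethered (E)-alkylidene δ-lactone C11 carboxylic acid
Product: 26 seco acid with C9–OH, O21–H and C11 CO2H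
Conditions: i-Bu2AlH (6 equiv), CH2Cl2, −78 to −20 °C; aq. KNaC4H4O6 (potassium sodium tartrate)
Reagents that add atoms: none
Why: The acid is first converted to its aluminium carboxylate, which is inert at low temperature. The conjugated lactone is reduced 1,2 through the lactol to the C9 allylic alcohol and O21–H; no stereocentre is touched.

**Step 17**
Reactants: 26 seco acid with C9–OH, O21–H and C11 CO2H
Product: 27 2-O-triethylsilyl-24-O-tert-butyldimethylsilyl ether of the target
Conditions: EDC·HCl, DMAP, CH2Cl2, 0 °C to rt
Reagents that add atoms: none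
Why: Carbodiimide lactonisation; only the primary C9 hydroxyl can form a six-membered ring with C11, and the trans relation at C13/C14 from step 14 is kept.

**Step 18**
Reactants: 27 2-O-triethylsilyl-24-O-tert-butyldimethylsilyl ether of the target
Product: 28 CNP0116574.1
Conditions: Bu4NF, AcOH (1:1), THF, rt to 40 °C
Reagents that add atoms: none
Why: Buffered fluoride cleaves the tertiary triethylsilyl and the secondary TBS ether without exposing the dienyl carbinol to acid or the β-hydroxy lactone to strong base.

## Compound list

1 | 1,4-dioxaspiro[4.5]dec-6-en-8-one | O=C1C=CC2(CC1)OCCO2 | starting material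
2 | 7-iodo-1,4-dioxaspiro[4.5]dec-6-en-8-one | O=C1CCC2(OCCO2)C=C1I | intermediate
3 | (8S)-7-iodo-1,4-dioxaspiro[4.5]dec-6-en-8-ol | O[C@H]1CCC2(OCCO2)C=C1I | intermediate
4 | tert-butyl{[(8S)-7-iodo-1,4-dioxaspiro[4.5]dec-6-en-8-yl]oxy}dimethylsilane | CC(C)(C)[Si](C)(C)O[C@H]1CCC2(OCCO2)C=C1I | intermediate
5 | tert-butyldimethyl{[(8S)-7-methyl-1,4-dioxaspiro[4.5]dec-6-en-8-yl]oxy}silane (methyl ketal) | CC(C)(C)[Si](C)(C)O[C@H]1CCC2(OCCO2)C=C1C | intermediate
6 | (4S)-4-(tert-butyldimethylsilyloxy)-3-methylcyclohex-2-en-1-one | CC(C)(C)[Si](C)(C)O[C@H]1CCC(=O)C=C1C | intermediate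
7 | but-3-en-1-ylmagnesium bromide | C=CCC[Mg]Br | starting material
8 | tert-butyl{[(1S,2S)-2-(but-3-en-1-yl)-2-methyl-4-(trimethylsilyloxy)cyclohex-3-en-1-yl]oxy}dimethylsilane (silyl enol ether of 9) | C=CCC[C@@]1(C)C=C(O[Si](C)(C)C)CC[C@@H]1O[Si](C)(C)C(C)(C)C | intermediate
9 | (3S,4S)-3-(but-3-en-1-yl)-4-(tert-butyldimethylsilyloxy)-3-methylcyclohexan-1-one | C=CCC[C@@]1(C)CC(=O)CC[C@@H]1O[Si](C)(C)C(C)(C)C | intermediate
10 | methyl acrylate | C=CC(=O)OC | starting material
11 | methyl (2E)-5-[(1S,2S)-2-(tert-butyldimethylsilyloxy)-1-methyl-5-oxocyclohexyl]pent-2-enoate | COC(=O)/C=C/CC[C@@]1(C)CC(=O)CC[C@@H]1O[Si](C)(C)C(C)(C)C | intermediate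
12 | methyl (1R,6S,7S)-7-(tert-butyldimethylsilyloxy)-1-hydroxy-6-methylbicyclo[4.3.1]decane-2-carboxylate (C2 epimers) | COC(=O)C2CCC[C@@]1(C)C[C@]2(O)CC[C@@H]1O[Si](C)(C)C(C)(C)C | intermediate
13 | methyl (1R,6S,7S)-7-(tert-butyldimethylsilyloxy)-1-hydroxy-6-methyl-2-(phenylselanyl)bicyclo[4.3.1]decane-2-carboxylate (selenide) | COC(=O)C2([Se]c3ccccc3)CCC[C@@]1(C)C[C@]2(O)CC[C@@H]1O[Si](C)(C)C(C)(C)C | intermediate
14 | selenoxide of 13 (2-phenylseleninyl) | COC(=O)C2([Se](=O)c3ccccc3)CCC[C@@]1(C)C[C@]2(O)CC[C@@H]1O[Si](C)(C)C(C)(C)C | intermediate
15 | methyl (1R,6S,7S)-7-(tert-butyldimethylsilyloxy)-1-hydroxy-6-methylbicyclo[4.3.1]dec-2-ene-2-carboxylate | COC(=O)C2=CCC[C@@]1(C)C[C@]2(O)CC[C@@H]1O[Si](C)(C)C(C)(C)C | intermediate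
16 | (diethoxyphosphoryl)acetic acid | CCOP(=O)(CC(=O)O)OCC | starting material
17 | methyl (1R,6S,7S)-7-(tert-butyldimethylsilyloxy)-1-{[(diethoxyphosphoryl)acetyl]oxy}-6-methylbicyclo[4.3.1]dec-2-ene-2-carboxylate | COC(=O)C2=CCC[C@@]1(C)C[C@]2(OC(=O)CP(=O)(OCC)OCC)CC[C@@H]1O[Si](C)(C)C(C)(C)C | intermediate
18 | 2-methylbut-3-yn-2-ol | CC(C)(O)C#C | starting material
19 | 4-methylpent-2-yne-1,4-diol | CC(C)(O)C#CCO | intermediate
20 | (2E)-4-methylpent-2-ene-1,4-diol | CC(C)(O)/C=C/CO | intermediate
21 | (2E)-4-hydroxy-4-methylpent-2-enal | CC(C)(O)/C=C/C=O | intermediate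
22 | (2E)-4-methyl-4-(triethylsilyloxy)pent-2-enal | CC(C)(O[Si](CC)(CC)CC)/C=C/C=O | intermediate
23 | Michael adduct: δ-lactone O21–C9(=O)–C8H[P(O)(OEt)2]–C14 bridging C20 and C14 of the bicyclo[4.3.1]decane, C11 methyl ester on C13 trans to C8, C24 OTBS, (13R,14S,17S,20R,24S), C8 epimers | CCOP(=O)(OCC)C1C(=O)O[C@@]23CC[C@H](O[Si](C)(C)C(C)(C)C)[C@](C)(C3)CC[C@H]1[C@H]2C(=O)OC | intermediate
24 | tethered lactone: as 23 but with C8=C7 (E, C6 anti to C9=O) carrying the (E)-3-methyl-3-(triethylsilyloxy)but-1-enyl group | CC(C)(O[Si](CC)(CC)CC)/C=C/C=C1/C(=O)O[C@@]23CC[C@H](O[Si](C)(C)C(C)(C)C)[C@](C)(C3)CC[C@H]1[C@H]2C(=O)OC | intermediate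
25 | C11 carboxylic acid of 24 | CC(C)(O[Si](CC)(CC)CC)/C=C/C=C1/C(=O)O[C@@]23CC[C@H](O[Si](C)(C)C(C)(C)C)[C@](C)(C3)CC[C@H]1[C@H]2C(=O)O | intermediate
26 | seco acid: bicyclo[4.3.1]decane with free O21–H, C11 CO2H on C13, and on C14 the (1E,3E)-dienyl unit with C9H2OH on C8; silyl ethers on O4 and O25; (13R,14S,17S,20R,24S) | CC(C)(O[Si](CC)(CC)CC)/C=C/C=C(/CO)[C@H]1CC[C@@]2(C)C[C@](O)(CC[C@@H]2O[Si](C)(C)C(C)(C)C)[C@@H]1C(O)=O | intermediate
27 | target with O4 as triethylsilyl ether and O25 as TBS ether | CC(C)(O[Si](CC)(CC)CC)/C=C/C=C1/COC(=O)[C@@H]2[C@@H]1CC[C@@]1(C)C[C@]2(O)CC[C@@H]1O[Si](C)(C)C(C)(C)C | intermediate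
28 | CNP0116574.1, (13R,14S,17S,20R,24S) | CC(C)(O)/C=C/C=C1/COC(=O)[C@@H]2[C@@H]1CC[C@@]1(C)C[C@]2(O)CC[C@@H]1O | target

## Step count and weak points

Total: 18 steps. Longest linear sequence: 14 steps (steps 1 to 9 and 14 to 18); steps 10 to 13 make the aldehyde branch.

**Step 14 (key step).** Three things may go wrong. The Michael addition may be slow or lie on the side of 17, so that adding 22 olefinates the uncyclised phosphonate. The C13 enolate may expel the O21 carboxylate and open the tether to a bridgehead alkene. The olefination of the hindered tertiary phosphonate anion may lose E selectivity. Fallback, from 15 back to 24: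
- O21 is acetylated (Ac2O, DMAP) to the acetate F6.
- KN(SiMe3)2 at −78 °C forms the acetate enolate, a stronger donor, which adds 6-endo to C14; a cold quench gives the saturated tethered lactone F7.
- Kinetic deprotonation at the less hindered C8 with LiN(i-Pr)2 and addition to 22 gives the aldol F8.
- Dehydration through the mesylate (MsCl, Et3N, then DBU) gives 24.

The alkene is then made by aldol condensation instead of phosphonate olefination.

**Step 7.** The copper enolate may be quenched before it closes the bridged seven-membered ring, because the chair with the axial chain has to be populated; the result is simple conjugate reduction. Fallback, from 11 back to 12: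
- Hydrogenation (H2, Pd/C) gives the saturated keto ester F1, which is also the product of the failed step.
- Me3SiOTf and Et3N mask the ketone as the silyl enol ether F2.
- LiN(i-Pr)2 then CBr4 brominate alpha to the ester to give the bromo enol ether F3.
- Dilute acid frees the ketone to give the bromo keto ester F4.
- SmI2 in THF at −78 °C generates the samarium enolate irreversibly and closes the ring to 12 (intramolecular Reformatsky reaction).

**Step 15.** Hydrolysis of the doubly flanked C11 methyl ester may be too slow, and long heating invites lactone cleavage or loss of O21 by β-elimination. Fallback, from 24 back to 27: i-Bu2AlH at −78 °C is applied to 24 itself to reduce the lactone to the diol methyl ester F9, and transesterification of C9–OH onto C11 (catalytic Ti(O-i-Pr)4, toluene, 80 °C) closes ring C to 27. This removes steps 15 to 17 but depends on the lactone being reduced before the hindered methyl ester.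

**Step 16.** The aluminium carboxylate may be reduced as the mixture warms, or the lactol may not collapse and reduction stops halfway. Fallback, from 25 back to 26: a limited amount of i-Bu2AlH at −78 °C gives the lactol acid F10, and NaBH4 with CeCl3·7H2O in MeOH reduces its ring-opened hydroxy dienal form 1,2 to 26. No aluminium hydride then meets the carboxylate above −78 °C.

**Step 9.** Acylation of the tertiary alcohol may stall, with the activated acid rearranging to the N-acylurea. Fallback, from 15 back to 17: bromoacetyl bromide and pyridine give the bromoacetate F5, and heating with P(OEt)3 at 110 °C (Michaelis–Arbuzov reaction) gives 17.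

## Further compounds

F1 | step 7 | methyl 5-[(1S,2S)-2-(tert-butyldimethylsilyloxy)-1-methyl-5-oxocyclohexyl]pentanoate | COC(=O)CCCC[C@@]1(C)CC(=O)CC[C@@H]1O[Si](C)(C)C(C)(C)C
F2 | step 7 | trimethylsilyl enol ether of F1 (C20=C22 isomer) | COC(=O)CCCC[C@@]1(C)CC(O[Si](C)(C)C)=CC[C@@H]1O[Si](C)(C)C(C)(C)C
F3 | step 7 | 2-bromo ester of F2 | COC(=O)C(Br)CCC[C@@]1(C)CC(O[Si](C)(C)C)=CC[C@@H]1O[Si](C)(C)C(C)(C)C
F4 | step 7 | methyl 2-bromo-5-[(1S,2S)-2-(tert-butyldimethylsilyloxy)-1-methyl-5-oxocyclohexyl]pentanoate | COC(=O)C(Br)CCC[C@@]1(C)CC(=O)CC[C@@H]1O[Si](C)(C)C(C)(C)C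
F5 | step 9 | methyl (1R,6S,7S)-1-[(bromoacetyl)oxy]-7-(tert-butyldimethylsilyloxy)-6-methylbicyclo[4.3.1]dec-2-ene-2-carboxylate | COC(=O)C2=CCC[C@@]1(C)C[C@]2(OC(=O)CBr)CC[C@@H]1O[Si](C)(C)C(C)(C)C
F6 | step 14 | methyl (1R,6S,7S)-1-acetoxy-7-(tert-butyldimethylsilyloxy)-6-methylbicyclo[4.3.1]dec-2-ene-2-carboxylate | COC(=O)C2=CCC[C@@]1(C)C[C@]2(OC(C)=O)CC[C@@H]1O[Si](C)(C)C(C)(C)C
F7 | step 14 | tethered saturated δ-lactone (C8H2) with C11 methyl ester, (13R,14R,17S,20R,24S) | C1C(=O)O[C@@]23CC[C@H](O[Si](C)(C)C(C)(C)C)[C@](C)(C3)CC[C@H]1[C@H]2C(=O)OC
F8 | step 14 | aldol adduct of F7 with 22 (C7 carbinol, mixture at C7 and C8) | CC(C)(O[Si](CC)(CC)CC)/C=C/C(O)C1C(=O)O[C@@]23CC[C@H](O[Si](C)(C)C(C)(C)C)[C@](C)(C3)CC[C@H]1[C@H]2C(=O)OC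
F9 | step 15 | methyl ester of seco acid 26 | CC(C)(O[Si](CC)(CC)CC)/C=C/C=C(/CO)[C@H]1CC[C@@]2(C)C[C@](O)(CC[C@@H]2O[Si](C)(C)C(C)(C)C)[C@@H]1C(=O)OC
F10 | step 16 | C9 lactol of acid 25 | CC(C)(O[Si](CC)(CC)CC)/C=C/C=C1/C(O)O[C@@]23CC[C@H](O[Si](C)(C)C(C)(C)C)[C@](C)(C3)CC[C@H]1[C@H]2C(=O)O
A1 | alternative 1 | 1-(methoxymethoxy)-7-(triethylsilyloxy)bicyclo[4.3.1]dec-6-en-2-one | O=C1CCCC2=C(O[Si](CC)(CC)CC)CC[C@@]1(OCOC)C2
A2 | alternative 2 | methyl 7-(2-tert-butoxy-2-oxoethyl)-2-(tert-butyldimethylsilyloxy)-4-[(tert-butyldimethylsilyloxy)methyl]-4-methylcyclohepta-1,5-diene-1-carboxylate | COC(=O)C1=C(O[Si](C)(C)C(C)(C)C)C[C@@](C)(CO[Si](C)(C)C(C)(C)C)C=C[C@@H]1CC(=O)OC(C)(C)C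
A3 | alternative 3 | tert-butyl 1-(tert-butyldimethylsilyloxy)-6-methyl-7-oxobicyclo[4.3.1]dec-2-ene-2-carboxylate | CC(C)(C)OC(=O)C2=CCC[C@@]1(C)C[C@]2(O[Si](C)(C)C(C)(C)C)CCC1=O
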